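Ring B is closed by forging C5–C6 (eudesmane numbering): a Mukaiyama aldol condensation joins C5 of a ring A enol silane, regiodefined by the asymmetric conjugate methylation that creates C10, to the C6 aldehyde of the side chain and gives the bicyclic enone with a C5=C6 double bond. The step exploits the 1,3-relationship of the oxygenated carbons C4 and C6 across the ring-fusion carbon C5 and leaves C5 trigonal. The trans ring fusion and the 6β-oxygen are then set by relay from the C10 methyl (4β-alcohol, directed 5β,6β-epoxide, palladium hydride to C5α). The precursor is a monocyclic silyl enol ether aldehyde.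

Key step: step 5

Remark on names: bicyclic compounds are also named with eudesmane numbering (ring A = C1 to C5 and C10, ring B = C5 to C10, methyl C14 on C10, methyl C15 on C4, isopropyl on C7). β is the face of the C10 methyl group, α the opposite face. All bicyclic compounds carry the 7β-isopropyl and 10β-methyl groups of the target, which is (3R,4R,5S,6R,7S,10S).

Step 1
Reactants: 1 methyl (2E)-4-bromobut-2-enoate
Product: 2 methyl (2R)-2-(propan-2-yl)but-3-enoate
Conditions: i-PrMgBr (1.2 equiv), CuBr·SMe2 (5 mol %), Taniaphos (6 mol %, enantiomer that gives the (R)-ester), CH2Cl2, −75 °C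
Reagents that add atoms: isopropylmagnesium bromide CC(C)[Mg]Br
Why: Copper-catalysed enantioselective allylic alkylation in which the alkylcopper species attacks C2 of the allylic bromide in the SN2′ sense and the chiral ferrocenyl diphosphine selects the enantiotopic face, which sets the future C7.

Step 2
Reactants: 2 methyl (2R)-2-(propan-2-yl)but-3-enoate; 3 3-bromocyclohex-2-en-1-one
Product: 5 methyl (2S)-4-(3-oxocyclohex-1-en-1-yl)-2-(propan-2-yl)butanoate, via alkylborane 4 (not isolated)
Conditions: 9-BBN-H (1.1 equiv), THF, 0 °C to rt; then 3, PdCl2(dppf) (3 mol %), aq. K3PO4, DMF, 50 °C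
Reagents that add atoms: none
Why: Anti-Markovnikov hydroboration of the terminal alkene followed by B-alkyl Suzuki–Miyaura cross-coupling with the β-bromo enone joins the side chain to the future C10; the stereocentre is not involved and no new one is formed.

Step 3
Reactants: 5 methyl (2S)-4-(3-oxocyclohex-1-en-1-yl)-2-(propan-2-yl)butanoate
Product: 7 methyl (2S)-4-[(1R)-1-methyl-3-(triethylsilyloxy)cyclohex-2-en-1-yl]-2-(propan-2-yl)butanoate, via aluminium enolate 6 (not isolated)
Conditions: Me3Al (1.3 equiv), Cu(OTf)2 (3 mol %), chiral phosphoramidite ligand (6 mol %, enantiomer that gives the (R)-configured quaternary carbon), Et2O, −30 °C; then Et3SiOTf (1.5 equiv), −30 to 0 °C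
Reagents that add atoms: trimethylaluminium C[Al](C)C; triethylsilyl trifluoromethanesulfonate CC[Si](CC)(CC)OS(=O)(=O)C(F)(F)F
Why: Copper-catalysed asymmetric conjugate addition of a methyl group to the β,β-disubstituted enone creates the C10 quaternary centre under control of the chiral ligand (the remote C7 centre is without influence), and O-silylation of the aluminium enolate fixes the enol double bond regiospecifically at C4=C5.

Step 4
Reactants: 7 methyl (2S)-4-[(1R)-1-methyl-3-(triethylsilyloxy)cyclohex-2-en-1-yl]-2-(propan-2-yl)butanoate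
Product: 8 (2S)-4-[(1R)-1-methyl-3-(triethylsilyloxy)cyclohex-2-en-1-yl]-2-(propan-2-yl)butanal
Conditions: i-Bu2AlH (1.1 equiv), toluene, −78 °C; aq. potassium sodium tartrate
Reagents that add atoms: none
Why: Half-reduction of the α-branched methyl ester stops at the aldehyde because the tetrahedral aluminium hemiacetal is stable at −78 °C, while the enol silane masks the ketone and the non-basic conditions leave C7 untouched.

Step 5
Reactants: 8 (2S)-4-[(1R)-1-methyl-3-(triethylsilyloxy)cyclohex-2-en-1-yl]-2-(propan-2-yl)butanal
Product: 10 (4aR,7S)-4a-methyl-7-(propan-2-yl)-3,4,4a,5,6,7-hexahydronaphthalen-1(2H)-one, via silyloxy ketone 9 (not isolated)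
Conditions: Sc(OTf)3 (10 mol %), CH2Cl2, −78 to 0 °C; then TsOH·H2O (10 mol %), rt
Reagents that add atoms: none
Why: Sc(OTf)3 activates the C6 aldehyde, which is attacked by C5 of the ring A enol silane through an open transition state with silyl transfer to the aldolate oxygen (intramolecular Mukaiyama aldol addition), and acid then removes triethylsilanol by β-elimination, so the overall change is an aldol condensation. Ring B closes in the 6-(enolexo)-exo-trig mode. The two transient stereocentres C5 and C6 of 9 are erased on purpose by the elimination, so no ring-fusion selectivity is asked of this step and C5 stays trigonal for the later hydride delivery. The selectivity that is needed is regiochemical (C5 and not C3), and it is secured by the position of the enol silane that step 3 delivers. The non-basic conditions should keep the epimerisable α-centre C7 of the aldehyde and the C10 quaternary centre unchanged.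

Step 6
Reactants: 10 (4aR,7S)-4a-methyl-7-(propan-2-yl)-3,4,4a,5,6,7-hexahydronaphthalen-1(2H)-one
Product: 11 (1S,4aR,7S)-1,4a-dimethyl-7-(propan-2-yl)-1,2,3,4,4a,5,6,7-octahydronaphthalen-1-ol
Conditions: MeLi (1.5 equiv), Et2O, −78 °C; H2O
Reagents that add atoms: methyllithium [Li]C
Why: 1,2-Addition of methyllithium to the enone carbonyl should occur from the α face, because the C10 methyl group stands perpendicular to the enone plane on the β face and 1,3 to C4, so the tertiary alcohol is 4β (substrate control).

Step 7
Reactants: 11 (1S,4aR,7S)-1,4a-dimethyl-7-(propan-2-yl)-1,2,3,4,4a,5,6,7-octahydronaphthalen-1-ol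
Product: 12 5β,6β-epoxyeudesman-4β-ol
Conditions: VO(acac)2 (5 mol %), t-BuOOH (1.5 equiv), toluene, 0 °C to rt
Reagents that add atoms: tert-butyl hydroperoxide CC(C)(C)OO
Why: Hydroxyl-directed epoxidation in which the vanadium alkoxide of the allylic 4β-alcohol delivers the peroxide oxygen to the same face of the C5=C6 bond, which gives the 5β,6β-oxirane and with it the β C6–O bond of the target.

Step 8
Reactants: 12 5β,6β-epoxyeudesman-4β-ol
Product: 13 5β,6β-epoxyeudesm-3-ene
Conditions: POCl3 (3 equiv), pyridine, 0 °C to rt
Reagents that add atoms: none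
Why: E2 dehydration of the axial tertiary alcohol through its dichlorophosphate removes the antiperiplanar axial H3α and gives the endocyclic C3=C4 alkene, elimination towards C5 being impossible because C5 is the fully substituted oxirane carbon.

Step 9
Reactants: 13 5β,6β-epoxyeudesm-3-ene
Product: 14 eudesm-3-en-6β-ol
Conditions: Pd2(dba)3·CHCl3 (2.5 mol %), n-Bu3P (10 mol %), HCO2H (5 equiv), Et3N (2 equiv), dioxane, rt
Reagents that add atoms: none
Why: Palladium-catalysed formate hydrogenolysis of the alkenyl oxirane, in which zerovalent palladium opens the allylic C5–O bond with inversion to a π-allyl complex on the α face and the hydride formed from formate is transferred to the more substituted terminus C5 on that same face, so H5 is α (trans ring fusion), the double bond stays at C3=C4 and the 6β C–O bond is untouched.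

Step 10
Reactants: 14 eudesm-3-en-6β-ol
Product: 15 eudesm-3-en-6β-yl benzoate
Conditions: BzCl (3 equiv), DMAP (0.2 equiv), pyridine, 60 °C
Reagents that add atoms: benzoyl chloride O=C(Cl)c1ccccc1
Why: DMAP-catalysed acylation of the hindered axial secondary alcohol with benzoyl chloride; no stereocentre is touched.

Step 11
Reactants: 15 eudesm-3-en-6β-yl benzoate
Product: 16 3α,4α-epoxyeudesman-6β-yl benzoate
Conditions: m-CPBA (1.3 equiv), NaHCO3, CH2Cl2, 0 °C
Reagents that add atoms: 3-chloroperbenzoic acid OOC(=O)c1cccc(Cl)c1
Why: Prilezhaev epoxidation of the trisubstituted alkene should take place from the α face, because the β face at C4 is screened by the syn-axial C10 methyl and 6β-benzoyloxy groups.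

Step 12
Reactants: 16 3α,4α-epoxyeudesman-6β-yl benzoate
Product: 17 3α,4β-dihydroxyeudesman-6β-yl benzoate
Conditions: HClO4 (cat.), THF–H2O, 0 °C to rt
Reagents that add atoms: water O
Why: Acid-catalysed trans-diaxial opening of the oxirane (Fürst–Plattner rule) at the tertiary carbon C4 from the β face, where the syn-axial benzoate carbonyl can assist, gives the 3α,4β-diol with inversion at C4 and retention at C3.

Compound list
1 | methyl (2E)-4-bromobut-2-enoate | BrC/C=C/C(=O)OC | starting material
2 | methyl (2R)-2-(propan-2-yl)but-3-enoate | CC(C)[C@@H](C(=O)OC)C=C | intermediate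
3 | 3-bromocyclohex-2-en-1-one | O=C1C=C(Br)CCC1 | starting material
4 | methyl (2S)-4-(9-borabicyclo[3.3.1]nonan-9-yl)-2-(propan-2-yl)butanoate (alkylborane, not isolated) | CC(C)[C@@H](C(=O)OC)CCB1C2CCCC1CCC2 | intermediate
5 | methyl (2S)-4-(3-oxocyclohex-1-en-1-yl)-2-(propan-2-yl)butanoate | CC(C)[C@@H](C(=O)OC)CCC1=CC(=O)CCC1 | intermediate
6 | methyl (2S)-4-[(1R)-3-(dimethylalumanyloxy)-1-methylcyclohex-2-en-1-yl]-2-(propan-2-yl)butanoate (aluminium enolate, not isolated) | CC(C)[C@@H](C(=O)OC)CC[C@@]1(C)CCCC(O[Al](C)C)=C1 | intermediate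
7 | methyl (2S)-4-[(1R)-1-methyl-3-(triethylsilyloxy)cyclohex-2-en-1-yl]-2-(propan-2-yl)butanoate | CC(C)[C@@H](C(=O)OC)CC[C@@]1(C)CCCC(O[Si](CC)(CC)CC)=C1 | intermediate
8 | (2S)-4-[(1R)-1-methyl-3-(triethylsilyloxy)cyclohex-2-en-1-yl]-2-(propan-2-yl)butanal | CC(C)[C@@H](C=O)CC[C@@]1(C)CCCC(O[Si](CC)(CC)CC)=C1 | intermediate
9 | (4aR,7S)-4a-methyl-7-(propan-2-yl)-8-(triethylsilyloxy)octahydronaphthalen-1(2H)-one, mixture of epimers at C8 and C8a (6-silyloxy-15-noreudesman-4-one, not isolated) | CC(C)[C@@H]1CC[C@@]2(C)CCCC(=O)C2C1O[Si](CC)(CC)CC | intermediate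
10 | (4aR,7S)-4a-methyl-7-(propan-2-yl)-3,4,4a,5,6,7-hexahydronaphthalen-1(2H)-one (15-noreudesm-5-en-4-one) | CC(C)[C@@H]1CC[C@@]2(C)CCCC(=O)C2=C1 | intermediate
11 | (1S,4aR,7S)-1,4a-dimethyl-7-(propan-2-yl)-1,2,3,4,4a,5,6,7-octahydronaphthalen-1-ol (eudesm-5-en-4β-ol) | CC(C)[C@@H]1CC[C@@]2(C)CCC[C@](C)(O)C2=C1 | intermediate
12 | 5β,6β-epoxyeudesman-4β-ol (4α-methyl) | CC(C)[C@@H]1CC[C@@]2(C)CCC[C@](C)(O)[C@]23O[C@H]13 | intermediate
13 | 5β,6β-epoxyeudesm-3-ene | CC(C)[C@@H]1CC[C@@]2(C)CCC=C(C)[C@]23O[C@H]13 | intermediate
14 | eudesm-3-en-6β-ol (5α-H, trans-fused) | CC(C)[C@@H]1CC[C@@]2(C)CCC=C(C)[C@@H]2[C@@H]1O | intermediate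
15 | eudesm-3-en-6β-yl benzoate (5α-H) | CC(C)[C@@H]1CC[C@@]2(C)CCC=C(C)[C@@H]2[C@@H]1OC(=O)c1ccccc1 | intermediate
16 | 3α,4α-epoxyeudesman-6β-yl benzoate (4β-methyl, 5α-H) | CC(C)[C@@H]1CC[C@@]2(C)CC[C@H]3O[C@@]3(C)[C@@H]2[C@@H]1OC(=O)c1ccccc1 | intermediate
17 | 3α,4β-dihydroxyeudesman-6β-yl benzoate = [(1R,2S,4aS,7R,8R,8aS)-7,8-dihydroxy-4a,8-dimethyl-2-(propan-2-yl)decahydronaphthalen-1-yl] benzoate | CC(C)[C@@H]1CC[C@@]2(C)CC[C@@H](O)[C@](C)(O)[C@@H]2[C@@H]1OC(=O)c1ccccc1 | target

Total step count: 12. Longest linear sequence: 12 steps, from compound 1 to compound 17.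

Steps most likely to fail

Step 8. The elimination may lose its regiocontrol and give the exocyclic C4=C15 alkene, and the neighbouring oxirane may be opened by chloride or ionise under the dehydrating conditions. The fallback sets out from 12 and comes back at 15, and it avoids the alkenyl oxirane altogether. Compound 12 is treated with Cp2TiCl (made from Cp2TiCl2 and Zn) and 1,4-cyclohexadiene in THF. Homolytic opening of the oxirane at its more substituted carbon gives the tertiary C5 radical, which should take a hydrogen atom from the α face because both titanium alkoxides and the C10 methyl are β. This gives eudesmane-4β,6β-diol F3. Selective benzoylation of the secondary 6β-hydroxyl (BzCl, DMAP, pyridine) gives 4β-hydroxyeudesman-6β-yl benzoate F4. Syn-elimination with the Burgess reagent (benzene, 50 °C), in which H5α, trans to the hydroxyl, cannot take part, then leads to 15.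

Step 9. The hydride may be delivered to the wrong allyl terminus (C3, which would leave a C4=C5 double bond), or the π-allyl complex may undergo β-hydride elimination to a dienol. The fallback sets out from 13 and comes back at 14. BF3·OEt2 (CH2Cl2, −78 °C) ionises the allylic C5–O bond, and the antiperiplanar H6α shifts to the α face of C5 (Meinwald rearrangement). This gives eudesm-3-en-6-one F5 with the trans ring fusion. Reduction with Li(s-Bu)3BH (THF, −78 °C) from the α face, the β face being blocked by the axial C10 methyl, then gives 14.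

Step 5. The enol silane may be protodesilylated before the C–C bond forms, the Lewis-acid-activated α-branched aldehyde may enolise and epimerise at C7, or the β-elimination may stay incomplete. The fallback sets out from 8 and comes back at 10, and it replaces the Lewis-acid aldol by a reductive one. NBS (THF, −78 °C) converts the enol silane regiospecifically into the α-bromo ketone (2S)-4-[(1R)-2-bromo-1-methyl-3-oxocyclohexyl]-2-(propan-2-yl)butanal F1. SmI2 (THF, −78 °C) then generates the samarium enolate at C5, which adds to the aldehyde in an intramolecular Reformatsky-type aldol reaction under neutral conditions and gives the β-hydroxy ketone 6-hydroxy-15-noreudesman-4-one F2. Mesylation (MsCl, Et3N) and elimination with DBU give 10.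

Further compounds
F1 | step 5 | (2S)-4-[(1R)-2-bromo-1-methyl-3-oxocyclohexyl]-2-(propan-2-yl)butanal (mixture at the CHBr carbon) | CC(C)[C@@H](C=O)CC[C@@]1(C)CCCC(=O)C1Br
F2 | step 5 | (4aR,7S)-8-hydroxy-4a-methyl-7-(propan-2-yl)octahydronaphthalen-1(2H)-one, mixture at C8 and C8a (6-hydroxy-15-noreudesman-4-one) | CC(C)[C@@H]1CC[C@@]2(C)CCCC(=O)C2C1O
F3 | step 8 | eudesmane-4β,6β-diol (5α-H) | CC(C)[C@@H]1CC[C@@]2(C)CCC[C@](C)(O)[C@@H]2[C@@H]1O
F4 | step 8 | 4β-hydroxyeudesman-6β-yl benzoate (5α-H) | CC(C)[C@@H]1CC[C@@]2(C)CCC[C@](C)(O)[C@@H]2[C@@H]1OC(=O)c1ccccc1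
F5 | step 9 | eudesm-3-en-6-one (5α-H) | CC(C)[C@@H]1CC[C@@]2(C)CCC=C(C)[C@@H]2C1=O
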